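North's plateau reading gave each charged reagent molecule a chance of 0.100 of standing as target: this is the reagent share f, the target concentration at a run's best reading divided by the reagent charged.

| setting | south-west | south | north | flask |
|---|---|---|---|---|
| solid substrate | 0.10 M | 0.15 M | 0.20 M | 0.20 M |
| reagent | 0.16 M | 0.16 M | 0.32 M | 0.160 M |
| remark | run made earlier | run made earlier | run made earlier |  |
| time |  |  |  | 4.0 d |

| run | time / d | target / % |
|---|---|---|
| south-west | 0.625 | 15 |
| south-west | 1.04 | 15 |
| south-west | 1.25 | 13 |
| south-west | 2.00 | 11 |
| south-west | 3.00 | 11 |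
| south-west | 5.00 | 3 |
| south | 0.625 | 11 |
| south | 1.04 | 11 |
| south | 1.25 | 13 |
| south | 2.00 | 10 |
| south | 3.00 | 9 |
| south | 5.00 | 4 |
| north | 0.625 | 13 |
| north | 1.04 | 16 |
| north | 1.67 | 16 |
| north | 3.00 | 16 |
| north | 5.00 | 8 |

(readings scatter by 1.5 percentage points)

- at the start none of the solid substrate is in solution
- a reading or a percentage of target counts all its forms, free or not

- the moment within 4.0 d at which there is most target
- the amount of target, in percent of the solid substrate charged, at that time

I went through the two charges in turn, asked what each should do, and then read what the earlier runs show; from south to north both charges change together.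

If target followed solid substrate, raising that charge would have kept the percentage. Instead, at 0.16 M reagent, the best reading went from 15 % in south-west to 13 % in south, so f read 0.0938 and 0.122.

A constant f means that target concentration grows with reagent, and north, with twice south-west's reagent and also more solid, read the 0.100 above.

Time I could only bound: north still read 16 % at 3.00 d but 8 % at 5.00 d.

For the flask, with reagent charge c_B and solid substrate charge c_S, I reckoned from north's f:

y = f c_B / c_S = 8.00 %

The forecast stood higher than my reckoning, at 9.5 % at 1.3 d, with target at “about 0.1 × reagent”.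

The flask gave 9.01 % at 2.54 d, later than forecast, which makes f 0.113; the neighbour with 0.40 M reagent gave 22.3 %, which makes f 0.112.

    solid substrate ⇌ dissolved substrate, rate k1*(cs1 - [dissolved substrate]) while solid is left; crystals form when [dissolved substrate] > cs1 (solubility = 0.0670 M, k = 5.45 × 10⁻⁵ s⁻¹)
    dissolved substrate + reagent ⇌ target (K = 5.30 M⁻¹, k = 1.58 × 10⁻⁴ M⁻¹ s⁻¹)
    2 dissolved substrate → side product (k = 1.11 × 10⁻⁴ M⁻¹ s⁻¹)
    solid product ⇌ target, rate k4*(cs4 - [target]) while solid is left; crystals form when [target] > cs4 (solubility = 0.0840 M, k = 2.36 × 10⁻⁴ s⁻¹)
    reagent ⇌ dormant form (K = 1.28, k = 2.74 × 10⁻⁵ s⁻¹)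

At 0.837 d the flask made dissolved substrate 1.09 times as fast as it used it up, each step taken net, a quasi-steady state, and at 2.00 d dissolved substrate stood at 27.4 % with 15.4 % solid substrate left. By 4.00 d, with solid substrate at 0 %, that ratio was 0.309, dissolved substrate 12.6 % and target 5.18 %.

(The data are calculated for an exercise.)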